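**Retrosynthetic overview**
- The C5 allylic alcohol is traced back through an (E)-enoate and an aldehyde to a nitrile (HWE olefination and two DIBAL-H reductions), leaving (2S,3S)-dihydrobenzofuran nitrile 11.
- Key disconnection: the O1–C7a and C3–C3a bonds of the dihydrofuran are cut together, giving syn-β-hydroxy sec-alkyl boronate 5 (carrying O1, C2, C3 and both stereocentres) and 1-bromo-2-iodoarene 9. The dihydrofuran is the only ring formed; both benzene rings are bought.
- Enabling feature: O1 and C3 sit 1,2 on the C2–C3 edge and both bond to the adjacent arene carbons C7a and C3a. The C2–OH is β to the C3–B bond, so it can direct transmetalation and then act as the O-nucleophile. C7a lies between C7–OMe and C3a and para to the C5 nitrile, so iodide at C3a and bromide at C7a fix the order of the two bond formations.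
- 5 comes from 3,4-dimethoxybenzaldehyde and 1,1-diborylethane (Cu-catalysed syn- and enantioselective 1,2-addition); 9 comes from 4-amino-3-methoxybenzonitrile (iodination, Sandmeyer).

Key step: step 5

Remark: the sense of induction in step 2 is taken to be selectable through the enantiomer of the phosphoramidite ligand; the (1S,2R) adduct is the one required.

Step 1
Reactants: 1 bis[(pinacolato)boryl]methane
Product: 3 1,1-bis[(pinacolato)boryl]ethane, via lithiated diborylmethane 2 (not isolated)
Conditions: LiTMP, THF, 0 °C; then MeI, 0 °C → rt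
Reagents that add atoms: iodomethane, CI
Why: Deprotonative alkylation of a geminal bis(boronate): LiTMP removes the C–H flanked by two boron atoms to give carbanion 2, which is methylated once by SN2 on iodomethane; no stereocentre is formed.

Step 2
Reactants: 3 1,1-bis[(pinacolato)boryl]ethane; 4 3,4-dimethoxybenzaldehyde
Product: 5 (1S,2R)-1-(3,4-dimethoxyphenyl)-2-(4,4,5,5-tetramethyl-1,3,2-dioxaborolan-2-yl)propan-1-ol
Conditions: Cu(MeCN)4PF6 (cat.), chiral monodentate phosphoramidite (cat.), LiOt-Am, THF, rt; H2O work-up
Reagents that add atoms: none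
Why: Copper-catalysed enantio- and diastereoselective 1,2-addition of a 1,1-diborylalkane to an aryl aldehyde: alkoxide-triggered boron-to-copper transmetalation gives a chiral α-boryl alkylcopper that adds to 4 through a closed transition state, the phosphoramidite ligand setting C1 and C2 together as the syn-(1S,2R) pair.

Step 3
Reactants: 6 4-amino-3-methoxybenzonitrile
Product: 7 4-amino-3-iodo-5-methoxybenzonitrile
Conditions: NIS, AcOH, rt
Reagents that add atoms: N-iodosuccinimide, O=C1CCC(=O)N1I
Why: Electrophilic aromatic iodination (SEAr) directed by the amino group, whose only free ortho or para position is the carbon ortho to NH2 and meta to the nitrile.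

Step 4
Reactants: 7 4-amino-3-iodo-5-methoxybenzonitrile
Product: 9 4-bromo-3-iodo-5-methoxybenzonitrile, via arenediazonium bromide 8 (not isolated)
Conditions: NaNO2, 48% aq. HBr, MeCN, 0 °C; then CuBr (cat.), 0 → 60 °C
Reagents that add atoms: hydrobromic acid, Br
Why: Sandmeyer reaction: diazotisation of the aniline and copper(I)-mediated replacement of N2 by bromide leave the C–I bond and the nitrile untouched.

Step 5
Reactants: 5 (1S,2R)-1-(3,4-dimethoxyphenyl)-2-(4,4,5,5-tetramethyl-1,3,2-dioxaborolan-2-yl)propan-1-ol; 9 4-bromo-3-iodo-5-methoxybenzonitrile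
Product: 11 (2S,3S)-2-(3,4-dimethoxyphenyl)-7-methoxy-3-methyl-2,3-dihydro-1-benzofuran-5-carbonitrile, via bromo alcohol 10 (not isolated)
Conditions: Pd(OAc)2 (5 mol%), RuPhos (10 mol%), KOH (3 equiv), THF–H2O 10:1, 70 °C (sealed), then 90 °C
Reagents that add atoms: none
Why: Proposed new method: a Pd-catalysed annulative cross-coupling in which Pd(0)/RuPhos first inserts into the C–I bond of 9, the potassium alkoxide of 5 binds that aryl–Pd centre and hands over the neighbouring boron-bearing carbon by inner-sphere transmetalation, and reductive elimination forms the C3–C3a bond of bromo alcohol 10. A second oxidative addition into the now flanking C7a–Br bond gives a six-membered aryl–Pd–alkoxide palladacycle, and C–O reductive elimination, eased by the para nitrile (which also allows direct SNAr as a parallel path to the same bond), closes the dihydrofuran as a five-membered ring by intramolecular ipso O-arylation (5-exo attack of O1 on C7a). The closest known reaction types are the β-hydroxyl-directed, stereoretentive Suzuki–Miyaura coupling of secondary pinacol boronates with aryl halides and the intramolecular Buchwald–Hartwig etherification of secondary alcohols; merging them in one operation on a 1-bromo-2-iodoarene is the new element. No stereocentre is created: C2 comes unchanged from 5 because its C–O bond is never broken, and C3 is transferred with retention in the transmetalation, so the syn-hydroxyboronate maps onto the trans-(2S,3S) ring. The step needs C-arylation before O-arylation and reaction at C3a before C7a; this is secured by the iodide at C3a against the more hindered bromide at C7a (between OMe and I) and by the free hydroxyl, which accelerates transmetalation over intermolecular etherification.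

Step 6
Reactants: 11 (2S,3S)-2-(3,4-dimethoxyphenyl)-7-methoxy-3-methyl-2,3-dihydro-1-benzofuran-5-carbonitrile
Product: 13 (2S,3S)-2-(3,4-dimethoxyphenyl)-7-methoxy-3-methyl-2,3-dihydro-1-benzofuran-5-carbaldehyde, via N-aluminoimine 12 (not isolated)
Conditions: DIBAL-H (1.2 equiv), toluene, −78 °C; then aq. Rochelle salt, rt
Reagents that add atoms: water, O
Why: Partial reduction of an aryl nitrile: one hydride from DIBAL-H gives N-aluminoimine 12, which resists further reduction at −78 °C and is hydrolysed to the aldehyde on work-up, C2 and C3 being remote and non-acidic.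

Step 7
Reactants: 13 (2S,3S)-2-(3,4-dimethoxyphenyl)-7-methoxy-3-methyl-2,3-dihydro-1-benzofuran-5-carbaldehyde
Product: 14 ethyl (2E)-3-[(2S,3S)-2-(3,4-dimethoxyphenyl)-7-methoxy-3-methyl-2,3-dihydro-1-benzofuran-5-yl]prop-2-enoate
Conditions: (EtO)2P(O)CH2CO2Et, NaH, THF, 0 °C → rt
Reagents that add atoms: triethyl phosphonoacetate, CCOC(=O)CP(=O)(OCC)OCC
Why: Horner–Wadsworth–Emmons olefination: the stabilised phosphonate anion adds reversibly to the aryl aldehyde and syn-elimination of phosphate under thermodynamic control gives the (E)-enoate.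

Step 8
Reactants: 14 ethyl (2E)-3-[(2S,3S)-2-(3,4-dimethoxyphenyl)-7-methoxy-3-methyl-2,3-dihydro-1-benzofuran-5-yl]prop-2-enoate
Product: 15 (2E)-3-[(2S,3S)-2-(3,4-dimethoxyphenyl)-7-methoxy-3-methyl-2,3-dihydro-1-benzofuran-5-yl]prop-2-en-1-ol
Conditions: DIBAL-H (2.5 equiv), CH2Cl2, −78 °C; aq. Rochelle salt
Reagents that add atoms: none
Why: DIBAL-H reduces the α,β-unsaturated ester in 1,2-fashion at low temperature to the allylic alcohol without touching the (E)-alkene, the aryl ethers or the two stereocentres.

**Compound list**
1 | bis[(pinacolato)boryl]methane | C(B1OC(C)(C)C(C)(C)O1)B1OC(C)(C)C(C)(C)O1 | starting material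
2 | lithiated bis[(pinacolato)boryl]methane | [Li]C(B1OC(C)(C)C(C)(C)O1)B1OC(C)(C)C(C)(C)O1 | intermediate
3 | 1,1-bis[(pinacolato)boryl]ethane | CC(B1OC(C)(C)C(C)(C)O1)B1OC(C)(C)C(C)(C)O1 | intermediate
4 | 3,4-dimethoxybenzaldehyde | COc1ccc(C=O)cc1OC | starting material
5 | (1S,2R)-1-(3,4-dimethoxyphenyl)-2-(4,4,5,5-tetramethyl-1,3,2-dioxaborolan-2-yl)propan-1-ol | COc1ccc([C@@H](O)[C@@H](C)B2OC(C)(C)C(C)(C)O2)cc1OC | intermediate
6 | 4-amino-3-methoxybenzonitrile | COc1cc(C#N)ccc1N | starting material
7 | 4-amino-3-iodo-5-methoxybenzonitrile | COc1cc(C#N)cc(I)c1N | intermediate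
8 | 4-cyano-2-iodo-6-methoxybenzenediazonium bromide | COc1cc(C#N)cc(I)c1[N+]#N.[Br-] | intermediate
9 | 4-bromo-3-iodo-5-methoxybenzonitrile | COc1cc(C#N)cc(I)c1Br | intermediate
10 | 4-bromo-3-[(1S,2S)-1-(3,4-dimethoxyphenyl)-1-hydroxypropan-2-yl]-5-methoxybenzonitrile | COc1ccc([C@@H](O)[C@@H](C)c2cc(C#N)cc(OC)c2Br)cc1OC | intermediate
11 | (2S,3S)-2-(3,4-dimethoxyphenyl)-7-methoxy-3-methyl-2,3-dihydro-1-benzofuran-5-carbonitrile | COc1ccc([C@H]2Oc3c(OC)cc(C#N)cc3[C@@H]2C)cc1OC | intermediate
12 | N-(diisobutylaluminio) aldimine of 13 | COc1ccc([C@H]2Oc3c(OC)cc(C=N[Al](CC(C)C)CC(C)C)cc3[C@@H]2C)cc1OC | intermediate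
13 | (2S,3S)-2-(3,4-dimethoxyphenyl)-7-methoxy-3-methyl-2,3-dihydro-1-benzofuran-5-carbaldehyde | COc1ccc([C@H]2Oc3c(OC)cc(C=O)cc3[C@@H]2C)cc1OC | intermediate
14 | ethyl (2E)-3-[(2S,3S)-2-(3,4-dimethoxyphenyl)-7-methoxy-3-methyl-2,3-dihydro-1-benzofuran-5-yl]prop-2-enoate | COc1ccc([C@H]2Oc3c(OC)cc(/C=C/C(=O)OCC)cc3[C@@H]2C)cc1OC | intermediate
15 | (2E)-3-[(2S,3S)-2-(3,4-dimethoxyphenyl)-7-methoxy-3-methyl-2,3-dihydro-1-benzofuran-5-yl]prop-2-en-1-ol | COc1ccc([C@H]2Oc3c(OC)cc(/C=C/CO)cc3[C@@H]2C)cc1OC | target

**Total step count:** 8
**Longest linear sequence:** 6 steps (6 → 15 through steps 3 to 8; equally 1 → 15 through steps 1, 2, 5 to 8)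

**Steps most likely to fail**

1. Step 5 (proposed new method). The cascade may stall after the first coupling. The slow transfer of the hindered secondary alkyl group may also be outrun by protodeboronation or base-induced boron–oxygen elimination of 5, or by β-hydride elimination at palladium. The fallback uses known chemistry, sets out from 9 and comes back at 11 through 10, which is now isolated. Palladium-catalysed ketone α-arylation of commercial 1-(3,4-dimethoxyphenyl)propan-1-one with 9 at the C–I bond (Pd2(dba)3, Xantphos, K3PO4, toluene, 80 °C) should give the racemic ketone 4-bromo-3-[1-(3,4-dimethoxyphenyl)-1-oxopropan-2-yl]-5-methoxybenzonitrile F1. Asymmetric hydrogenation under dynamic kinetic resolution (Ru diphosphine/diamine catalyst, t-BuOK, i-PrOH, H2) should then give the syn-(1S,2S) alcohol 10: the acidic α-centre equilibrates, hydride is delivered in the Felkin sense, and the catalyst enantiomer is chosen accordingly. Copper-catalysed intramolecular Ullmann etherification (CuI, 1,10-phenanthroline, Cs2CO3, toluene, 110 °C) then closes the ring to 11 with retention at both centres.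

2. Step 2. Facial control in the addition of the α-boryl alkylcopper to the electron-rich aldehyde may be insufficient, so that enantiomeric purity is eroded. The fallback replaces asymmetric catalysis by resolution, sets out from 3 and 4 and comes back at 5. The same copper-catalysed addition is run with an achiral ligand (for example triphenyl phosphite), which should give the racemic syn adduct, that is 5 together with its enantiomer (1R,2S)-1-(3,4-dimethoxyphenyl)-2-(4,4,5,5-tetramethyl-1,3,2-dioxaborolan-2-yl)propan-1-ol F2. The two are separated by preparative chromatography on a chiral stationary phase, and 5 is taken on.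

3. Step 6. The N-aluminoimine may be reduced further to the benzylic amine, or the imine may be hydrolysed incompletely on work-up. The fallback replaces partial reduction by a hydrolysis–reduction–oxidation sequence, sets out from 11 and comes back at 13. Basic hydrolysis of the nitrile (NaOH, EtOH–H2O, reflux, then acidification) should give (2S,3S)-2-(3,4-dimethoxyphenyl)-7-methoxy-3-methyl-2,3-dihydro-1-benzofuran-5-carboxylic acid F3. Borane reduction (BH3·THF, 0 °C → rt) should give [(2S,3S)-2-(3,4-dimethoxyphenyl)-7-methoxy-3-methyl-2,3-dihydro-1-benzofuran-5-yl]methanol F4, and MnO2 (CH2Cl2, rt) oxidises this benzylic alcohol to 13.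

**Further compounds**
F1 | step 5 | 4-bromo-3-[1-(3,4-dimethoxyphenyl)-1-oxopropan-2-yl]-5-methoxybenzonitrile (racemic) | COc1ccc(C(=O)C(C)c2cc(C#N)cc(OC)c2Br)cc1OC
F2 | step 2 | (1R,2S)-1-(3,4-dimethoxyphenyl)-2-(4,4,5,5-tetramethyl-1,3,2-dioxaborolan-2-yl)propan-1-ol | COc1ccc([C@H](O)[C@H](C)B2OC(C)(C)C(C)(C)O2)cc1OC
F3 | step 6 | (2S,3S)-2-(3,4-dimethoxyphenyl)-7-methoxy-3-methyl-2,3-dihydro-1-benzofuran-5-carboxylic acid | COc1ccc([C@H]2Oc3c(OC)cc(C(=O)O)cc3[C@@H]2C)cc1OC
F4 | step 6 | [(2S,3S)-2-(3,4-dimethoxyphenyl)-7-methoxy-3-methyl-2,3-dihydro-1-benzofuran-5-yl]methanol | COc1ccc([C@H]2Oc3c(OC)cc(CO)cc3[C@@H]2C)cc1OC
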